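**Plan**
- Retrosynthesis: the thirteen O–CH3 bonds are cut first, then the ring D–O–ring E ether and the ring B–O–ring C ether. This leaves a ring C–D diphenol, a ring A–B bromide and a ring E bromide.
- Ring D carries five neighbouring oxygen-bearing carbons (C1 ether to ring C, C2 ether to ring E, C3–C5 hydroxyl) and one CH (C6). Cutting C5–C6 opens it to a dienylketene and, one stage back, to a 4-silyloxy-4-(1-aryloxyvinyl)-2,3-dimethoxycyclobutenone.
- C2–C5 with their oxygens are the four carbons of dimethyl squarate. C1 and C6 are the two carbons of the vinyl ether of ring C, which is joined to squarate as its α-lithio derivative.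
- Forward: ring C vinyl ether → cyclobutenone → thermal closure of ring D → methylation, desilylation → ring A–B bromide onto the open ring C phenol → ring E bromide onto the crowded ring D phenol → BBr3.
- The target is achiral. The one stereocentre on the way (C4 of the cyclobutenone, racemic) is erased on aromatisation. Regiochemistry is settled by the mechanism: the former carbinol oxygen (C2) keeps its silyl group and the former ketene oxygen (C5) emerges as the only free phenol.

Key step: step 5

Remark: rings are lettered A to E from the 2,4,6-trihydroxyphenyl end to the 3,4,5-trihydroxyphenyl end, ring D is numbered as above, and compounds 1, 5, 14, 16 and 19 are assumed to be purchasable.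

Step 1
Reactants: 1 2,6-dimethoxy-1,4-benzoquinone
Product: 2 2,6-dimethoxybenzene-1,4-diol
Conditions: Na2S2O4, H2O/EtOAc, rt, Ar
Reagents that add atoms: none
Why: Dithionite reduction of a 1,4-benzoquinone to its hydroquinone is fast in a two-phase system, and the product is carried on under argon to avoid reoxidation.

Step 2
Reactants: 2 2,6-dimethoxybenzene-1,4-diol
Product: 3 2,6-dimethoxy-4-[(triisopropylsilyl)oxy]phenol
Conditions: TIPSCl, imidazole, DMF, 0 °C
Reagents that add atoms: chlorotriisopropylsilane, CC(C)[Si](Cl)(C(C)C)C(C)C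
Why: Silylation with a bulky chlorosilane should select the hydroxyl flanked by two hydrogens over the hydrogen-bonded one between two methoxy groups, and the silyl ether later shields the neighbouring ring positions from metalation.

Step 3
Reactants: 3 2,6-dimethoxy-4-[(triisopropylsilyl)oxy]phenol
Product: 4 [3,5-dimethoxy-4-(vinyloxy)phenoxy]triisopropylsilane
Conditions: vinyl acetate, [Ir(cod)Cl]2 (1 mol %), Na2CO3, toluene, 100 °C
Reagents that add atoms: vinyl acetate, CC(=O)OC=C
Why: Iridium-catalysed transfer vinylation of phenols with vinyl acetate (addition of the iridium phenoxide across the vinyl group, then β-acetate elimination) should convert the hindered phenol under weakly basic conditions that leave the aryl silyl ether alone.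

Step 4
Reactants: 4 [3,5-dimethoxy-4-(vinyloxy)phenoxy]triisopropylsilane; 5 dimethyl squarate
Product: 8 racemic 4-[(tert-butyldimethylsilyl)oxy]-4-{1-[2,6-dimethoxy-4-(triisopropylsilyloxy)phenoxy]vinyl}-2,3-dimethoxycyclobut-2-en-1-one, via vinyllithium 6 (not isolated), via lithium alkoxide 7 (not isolated)
Conditions: t-BuLi, THF, −78 °C; cannulate into 5, THF, −78 °C; TBSOTf, −78 → −20 °C
Reagents that add atoms: tert-butyldimethylsilyl trifluoromethanesulfonate, CC(C)(C)[Si](C)(C)OS(=O)(=O)C(F)(F)F
Why: α-Lithiation of a vinyl ether at the vinylic C–H next to oxygen (helped here by chelation of lithium by an ortho methoxy group), 1,2-addition of the vinyllithium to one carbonyl of the squarate ester and in-flask O-silylation of the tertiary lithium alkoxide are standard operations of squarate chemistry, and the new quaternary centre forms as a racemate that step 5 erases.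

Step 5
Reactants: 8 racemic 4-[(tert-butyldimethylsilyl)oxy]-4-{1-[2,6-dimethoxy-4-(triisopropylsilyloxy)phenoxy]vinyl}-2,3-dimethoxycyclobut-2-en-1-one
Product: 11 4-[(tert-butyldimethylsilyl)oxy]-5-{2,6-dimethoxy-4-[(triisopropylsilyl)oxy]phenoxy}-2,3-dimethoxyphenol, via dienylketene 9 (not isolated), via cyclohexadienone 10 (not isolated)
Conditions: toluene (degassed), 110 °C, Ar
Reagents that add atoms: none
Why: Heating cleaves the C1–C4 bond of the cyclobutenone in a conrotatory 4π electrocyclic opening in which the silyloxy donor on C4 rotates outward, so the 1-aryloxyvinyl group turns inward and sits cis to the ketene in 9. The ketene carbon then bonds to the terminal CH2 of the vinyl group in a thermally allowed disrotatory 6π electrocyclisation, which closes the six-membered carbocycle, forms the ring D C5–C6 bond and gives cyclohexa-2,4-dienone 10, which enolises irreversibly to phenol 11. This is the Moore rearrangement of 4-alkenyl-4-oxycyclobutenones made from squarate esters, known for 4-hydroxy, 4-alkoxy and 4-silyloxy substrates, α-alkoxyvinyl groups included. No stereocentre is created, and the racemic C4 centre becomes an sp2 carbon. The step needs inward rotation of the vinyl group and a defined oxygenation pattern: the outward preference of the oxygen donor secures the first, and the connectivity of 8 places the aryloxy carbon (C1) next to the silyloxy carbon (C2). Because the silyl group stays on the former carbinol oxygen, only the C5 hydroxyl is free, so the two new oxygens are told apart without relying on steric differences.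

Step 6
Reactants: 11 4-[(tert-butyldimethylsilyl)oxy]-5-{2,6-dimethoxy-4-[(triisopropylsilyl)oxy]phenoxy}-2,3-dimethoxyphenol
Product: 12 tert-butyl{2-[2,6-dimethoxy-4-(triisopropylsilyloxy)phenoxy]-4,5,6-trimethoxyphenoxy}dimethylsilane
Conditions: MeI, K2CO3, acetone, 50 °C
Reagents that add atoms: iodomethane, CI
Why: Williamson O-methylation of the single free phenol is unambiguous, and the crowded aryl silyl ethers should tolerate K2CO3 in acetone.

Step 7
Reactants: 12 tert-butyl{2-[2,6-dimethoxy-4-(triisopropylsilyloxy)phenoxy]-4,5,6-trimethoxyphenoxy}dimethylsilane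
Product: 13 4-(2-hydroxy-3,4,5-trimethoxyphenoxy)-3,5-dimethoxyphenol
Conditions: Bu4NF, AcOH, THF, 0 °C → rt
Reagents that add atoms: none
Why: Fluoride-driven desilylation removes both aryl silyl ethers at once, and buffering with acetic acid keeps the electron-rich phenols protonated and less prone to air oxidation.

Step 8
Reactants: 14 1-iodo-3,5-dimethoxybenzene
Product: 15 2-bromo-1-iodo-3,5-dimethoxybenzene
Conditions: NBS, MeCN, 0 °C → rt
Reagents that add atoms: N-bromosuccinimide, O=C1CCC(=O)N1Br
Why: Electrophilic aromatic bromination of a 5-substituted 1,3-dimethoxybenzene should go to C2, para to one methoxy group and ortho to the other, in preference to the more crowded position between the two methoxy groups.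

Step 9
Reactants: 15 2-bromo-1-iodo-3,5-dimethoxybenzene; 16 2,4,6-trimethoxyphenol
Product: 17 2-bromo-1,5-dimethoxy-3-(2,4,6-trimethoxyphenoxy)benzene
Conditions: CuI (10 mol %), picolinic acid (20 mol %), K3PO4, DMSO, 80 °C, Ar
Reagents that add atoms: none
Why: Ullmann-type diaryl ether coupling with CuI and picolinic acid, a system suited to 2,6-disubstituted phenols, should occur at the C–I bond only, since iodide is the better leaving group and the bromide ends up between an aryloxy and a methoxy group, out of reach of a hindered phenoxide.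

Step 10
Reactants: 13 4-(2-hydroxy-3,4,5-trimethoxyphenoxy)-3,5-dimethoxyphenol; 17 2-bromo-1,5-dimethoxy-3-(2,4,6-trimethoxyphenoxy)benzene
Product: 18 6-{2,6-dimethoxy-4-[2,4-dimethoxy-6-(2,4,6-trimethoxyphenoxy)phenoxy]phenoxy}-2,3,4-trimethoxyphenol
Conditions: CuI (20 mol %), 2,2,6,6-tetramethylheptane-3,5-dione, Cs2CO3, NMP, 120 °C, Ar
Reagents that add atoms: none
Why: Ullmann ether coupling with a β-diketone ligand for electron-rich ortho-substituted bromides should be chemoselective by steric matching, because the doubly ortho-substituted bromide can be reached by the unhindered ring C phenoxide but not by the ring D phenoxide lodged between an aryloxy and a methoxy group.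

Step 11
Reactants: 18 6-{2,6-dimethoxy-4-[2,4-dimethoxy-6-(2,4,6-trimethoxyphenoxy)phenoxy]phenoxy}-2,3,4-trimethoxyphenol; 19 5-bromo-1,2,3-trimethoxybenzene
Product: 20 tridecamethyl ether of the target (rings A to E, all thirteen hydroxyls as OMe)
Conditions: CuI (20 mol %), picolinic acid, K3PO4, DMSO, 100 °C, Ar
Reagents that add atoms: none
Why: Ullmann ether coupling with CuI and picolinic acid should join the remaining crowded ring D phenol to an aryl bromide that has no ortho substituents, the pairing this ligand system handles best.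

Step 12
Reactants: 20 tridecamethyl ether of the target
Product: 21 CNP0243665.0, 4-(3,4,5-trihydroxyphenoxy)-5-{2,6-dihydroxy-4-[2,4-dihydroxy-6-(2,4,6-trihydroxyphenoxy)phenoxy]phenoxy}benzene-1,2,3-triol
Conditions: BBr3 (large excess), CH2Cl2, −78 °C → rt; H2O work-up under Ar
Reagents that add atoms: none
Why: BBr3 demethylation (Lewis acid complexation, then SN2 attack of bromide on methyl) cleaves aryl methyl ethers while diaryl ether bonds, which offer no sp3 carbon, stay intact.

**Compound list**
1 | 2,6-dimethoxy-1,4-benzoquinone | COC1=CC(=O)C=C(OC)C1=O | starting material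
2 | 2,6-dimethoxybenzene-1,4-diol | COc1cc(O)cc(OC)c1O | intermediate
3 | 2,6-dimethoxy-4-[(triisopropylsilyl)oxy]phenol | COc1cc(O[Si](C(C)C)(C(C)C)C(C)C)cc(OC)c1O | intermediate
4 | [3,5-dimethoxy-4-(vinyloxy)phenoxy]triisopropylsilane | C=COc1c(OC)cc(O[Si](C(C)C)(C(C)C)C(C)C)cc1OC | intermediate
5 | dimethyl squarate (3,4-dimethoxycyclobut-3-ene-1,2-dione) | COC1=C(OC)C(=O)C1=O | starting material
6 | 1-[2,6-dimethoxy-4-(triisopropylsilyloxy)phenoxy]vinyllithium (formed in the flask) | [Li]C(=C)Oc1c(OC)cc(O[Si](C(C)C)(C(C)C)C(C)C)cc1OC | intermediate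
7 | racemic lithium 1-{1-[2,6-dimethoxy-4-(triisopropylsilyloxy)phenoxy]vinyl}-2,3-dimethoxy-4-oxocyclobut-2-en-1-olate (formed in the flask) | COC1=C(OC)C([O-])(C(=C)Oc2c(OC)cc(O[Si](C(C)C)(C(C)C)C(C)C)cc2OC)C1=O.[Li+] | intermediate
8 | racemic 4-[(tert-butyldimethylsilyl)oxy]-4-{1-[2,6-dimethoxy-4-(triisopropylsilyloxy)phenoxy]vinyl}-2,3-dimethoxycyclobut-2-en-1-one | COC1=C(OC)C(O[Si](C)(C)C(C)(C)C)(C(=C)Oc2c(OC)cc(O[Si](C(C)C)(C(C)C)C(C)C)cc2OC)C1=O | intermediate
9 | 4-[(tert-butyldimethylsilyl)oxy]-5-[2,6-dimethoxy-4-(triisopropylsilyloxy)phenoxy]-2,3-dimethoxyhexa-1,3,5-trien-1-one, aryloxyvinyl group cis to the ketene across C3=C4 (formed in the flask) | O=C=C(OC)/C(OC)=C(/O[Si](C)(C)C(C)(C)C)C(=C)Oc1c(OC)cc(O[Si](C(C)C)(C(C)C)C(C)C)cc1OC | intermediate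
10 | 4-[(tert-butyldimethylsilyl)oxy]-5-[2,6-dimethoxy-4-(triisopropylsilyloxy)phenoxy]-2,3-dimethoxycyclohexa-2,4-dien-1-one (formed in the flask) | O=C1CC(Oc2c(OC)cc(O[Si](C(C)C)(C(C)C)C(C)C)cc2OC)=C(O[Si](C)(C)C(C)(C)C)C(OC)=C1OC | intermediate
11 | 4-[(tert-butyldimethylsilyl)oxy]-5-{2,6-dimethoxy-4-[(triisopropylsilyl)oxy]phenoxy}-2,3-dimethoxyphenol | COc1c(O)cc(Oc2c(OC)cc(O[Si](C(C)C)(C(C)C)C(C)C)cc2OC)c(O[Si](C)(C)C(C)(C)C)c1OC | intermediate
12 | tert-butyl{2-[2,6-dimethoxy-4-(triisopropylsilyloxy)phenoxy]-4,5,6-trimethoxyphenoxy}dimethylsilane | COc1cc(Oc2c(OC)cc(O[Si](C(C)C)(C(C)C)C(C)C)cc2OC)c(O[Si](C)(C)C(C)(C)C)c(OC)c1OC | intermediate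
13 | 4-(2-hydroxy-3,4,5-trimethoxyphenoxy)-3,5-dimethoxyphenol | COc1cc(Oc2c(OC)cc(O)cc2OC)c(O)c(OC)c1OC | intermediate
14 | 1-iodo-3,5-dimethoxybenzene | COc1cc(I)cc(OC)c1 | starting material
15 | 2-bromo-1-iodo-3,5-dimethoxybenzene | COc1cc(I)c(Br)c(OC)c1 | intermediate
16 | 2,4,6-trimethoxyphenol | COc1cc(OC)c(O)c(OC)c1 | starting material
17 | 2-bromo-1,5-dimethoxy-3-(2,4,6-trimethoxyphenoxy)benzene | COc1cc(OC)c(Oc2cc(OC)cc(OC)c2Br)c(OC)c1 | intermediate
18 | 6-{2,6-dimethoxy-4-[2,4-dimethoxy-6-(2,4,6-trimethoxyphenoxy)phenoxy]phenoxy}-2,3,4-trimethoxyphenol | COc1cc(OC)c(Oc2cc(OC)cc(OC)c2Oc2cc(OC)c(Oc3cc(OC)c(OC)c(OC)c3O)c(OC)c2)c(OC)c1 | intermediate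
19 | 5-bromo-1,2,3-trimethoxybenzene | COc1cc(Br)cc(OC)c1OC | starting material
20 | tridecamethyl ether of the target | COc1cc(OC)c(Oc2cc(OC)cc(OC)c2Oc2cc(OC)c(Oc3cc(OC)c(OC)c(OC)c3Oc3cc(OC)c(OC)c(OC)c3)c(OC)c2)c(OC)c1 | intermediate
21 | CNP0243665.0, 4-(3,4,5-trihydroxyphenoxy)-5-{2,6-dihydroxy-4-[2,4-dihydroxy-6-(2,4,6-trihydroxyphenoxy)phenoxy]phenoxy}benzene-1,2,3-triol | Oc1cc(O)c(Oc2cc(O)cc(O)c2Oc2cc(O)c(Oc3cc(O)c(O)c(O)c3Oc3cc(O)c(O)c(O)c3)c(O)c2)c(O)c1 | target

**Step count**
Total: 12 steps. Longest linear sequence: 10 steps (steps 1–7 and 10–12, from 1); the ring A–B bromide 17 is made in 2 steps (8 and 9).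

**Steps most likely to fail**

Step 4. The risk is that t-BuLi metalates the ring C–H bonds between the methoxy and silyloxy groups, or that the 1-aryloxyvinyllithium loses lithium aryloxide by α-elimination before it meets the squarate. The fallback generates the same anion by tin–lithium exchange and sets out from 3. Its potassium salt (KH, THF) is added to trichloroethylene to give {4-[(E)-1,2-dichlorovinyloxy]-3,5-dimethoxyphenoxy}triisopropylsilane F1. Treatment with n-BuLi (THF, −78 → −40 °C, then aqueous NH4Cl) causes elimination and chlorine–lithium exchange and should give (4-ethynyloxy-3,5-dimethoxyphenoxy)triisopropylsilane F2. Hydrostannation with Bu3SnH and Pd(PPh3)4 places tin on the oxygen-bearing carbon, giving tributyl{1-[2,6-dimethoxy-4-(triisopropylsilyloxy)phenoxy]vinyl}stannane F3. Exchange with n-BuLi at −78 °C then delivers vinyllithium 6 within minutes and with no alkyllithium base left over for ring metalation. The route is rejoined at 6.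

Step 10. The risk is slow C–O bond formation at the electron-rich, doubly ortho-substituted C–Br bond of 17, so that reductive loss of bromine and decay of the diphenol outrun the coupling. The fallback brings ring B in as an activated ortho-formyl bromide and adds ring A last from a cheap bromide used in excess; it sets out from 13. Coupling of 13 with commercial 2-bromo-3,5-dimethoxybenzaldehyde (CuI, picolinic acid, K3PO4, DMSO, 90 °C) at the unhindered ring C phenol should give 2-[4-(2-hydroxy-3,4,5-trimethoxyphenoxy)-3,5-dimethoxyphenoxy]-3,5-dimethoxybenzaldehyde F4. Coupling of its ring D phenol with 19 under the conditions of step 11 gives 2-{3,5-dimethoxy-4-[3,4,5-trimethoxy-2-(3,4,5-trimethoxyphenoxy)phenoxy]phenoxy}-3,5-dimethoxybenzaldehyde F5. Baeyer–Villiger (Dakin-type) oxidation with mCPBA in CH2Cl2 at 0 °C converts the aldehyde into 2-{3,5-dimethoxy-4-[3,4,5-trimethoxy-2-(3,4,5-trimethoxyphenoxy)phenoxy]phenoxy}-3,5-dimethoxyphenyl formate F6. K2CO3 in MeOH cleaves it in the same flask to 2-{3,5-dimethoxy-4-[3,4,5-trimethoxy-2-(3,4,5-trimethoxyphenoxy)phenoxy]phenoxy}-3,5-dimethoxyphenol F7. Ullmann coupling of F7 with an excess of commercial 2-bromo-1,3,5-trimethoxybenzene (CuI, 2,2,6,6-tetramethylheptane-3,5-dione, Cs2CO3, NMP, 120 °C) rejoins the route at 20, so steps 10 and 11 are both bypassed.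

Step 11. The risk is sluggish exchange and coupling at the crowded ring D phenoxide, which would leave the phenol unchanged while the bromide is reduced or homocoupled. The fallback is a metal-free arylation with a diaryliodonium salt and sets out from 18. Oxidation of commercial 5-iodo-1,2,3-trimethoxybenzene with mCPBA and TsOH·H2O in MeCN, followed by 1,3,5-trimethoxybenzene, gives (3,4,5-trimethoxyphenyl)(2,4,6-trimethoxyphenyl)iodonium 4-methylbenzenesulfonate F8. With 18 and K2CO3 in toluene at 50 °C the phenoxide should attack iodine and couple with the less electron-rich 3,4,5-trimethoxyphenyl group, the 2,4,6-trimethoxyphenyl group acting as the non-transferred ligand. The route is rejoined at 20.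

**Further compounds**
F1 | step 4 | {4-[(E)-1,2-dichlorovinyloxy]-3,5-dimethoxyphenoxy}triisopropylsilane | Cl/C=C(/Cl)Oc1c(OC)cc(O[Si](C(C)C)(C(C)C)C(C)C)cc1OC
F2 | step 4 | (4-ethynyloxy-3,5-dimethoxyphenoxy)triisopropylsilane | C#COc1c(OC)cc(O[Si](C(C)C)(C(C)C)C(C)C)cc1OC
F3 | step 4 | tributyl{1-[2,6-dimethoxy-4-(triisopropylsilyloxy)phenoxy]vinyl}stannane | C=C(Oc1c(OC)cc(O[Si](C(C)C)(C(C)C)C(C)C)cc1OC)[Sn](CCCC)(CCCC)CCCC
F4 | step 10 | 2-[4-(2-hydroxy-3,4,5-trimethoxyphenoxy)-3,5-dimethoxyphenoxy]-3,5-dimethoxybenzaldehyde | O=Cc1cc(OC)cc(OC)c1Oc1cc(OC)c(Oc2cc(OC)c(OC)c(OC)c2O)c(OC)c1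
F5 | step 10 | 2-{3,5-dimethoxy-4-[3,4,5-trimethoxy-2-(3,4,5-trimethoxyphenoxy)phenoxy]phenoxy}-3,5-dimethoxybenzaldehyde | O=Cc1cc(OC)cc(OC)c1Oc1cc(OC)c(Oc2cc(OC)c(OC)c(OC)c2Oc2cc(OC)c(OC)c(OC)c2)c(OC)c1
F6 | step 10 | 2-{3,5-dimethoxy-4-[3,4,5-trimethoxy-2-(3,4,5-trimethoxyphenoxy)phenoxy]phenoxy}-3,5-dimethoxyphenyl formate | O=COc1cc(OC)cc(OC)c1Oc1cc(OC)c(Oc2cc(OC)c(OC)c(OC)c2Oc2cc(OC)c(OC)c(OC)c2)c(OC)c1
F7 | step 10 | 2-{3,5-dimethoxy-4-[3,4,5-trimethoxy-2-(3,4,5-trimethoxyphenoxy)phenoxy]phenoxy}-3,5-dimethoxyphenol | Oc1cc(OC)cc(OC)c1Oc1cc(OC)c(Oc2cc(OC)c(OC)c(OC)c2Oc2cc(OC)c(OC)c(OC)c2)c(OC)c1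
F8 | step 11 | (3,4,5-trimethoxyphenyl)(2,4,6-trimethoxyphenyl)iodonium 4-methylbenzenesulfonate | COc1cc([I+]c2c(OC)cc(OC)cc2OC)cc(OC)c1OC.Cc1ccc(cc1)S(=O)(=O)[O-]
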